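**Retrosynthetic overview**
1. Target 28 ⇐ penta-MOM flavanone 26 (global MOM cleavage) ⇐ 2'-hydroxychalcone 25 by an enantioselective 6-endo oxa-Michael closure (ring C, the only ring that is built; sets C2).
2. 25 ⇐ Claisen–Schmidt condensation of ring-A acetophenone 21 with ring-B aldehyde 24.
3. 21 ⇐ phenol 19 (ortho-lithiation/acetylation). The side chain of 19 is built on the arene by three consecutive 1,2-boronate shifts: aryl→CH2 (benzylboronate 8), benzyl→C with inversion onto a (+)-sparteine-derived lithiated ester (sets the side-chain centre, 13), then sec-alkyl→isopropenyl carbon with retention (Zweifel).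
4. Both benzene rings come from resorcinol 1: bis-MOM ether 2, Ir-catalysed meta C–H borylation/oxidation to phenol 4, then TBS ether 5 (ring A) or tris-MOM ether 22 → aldehyde 24 (ring B).
5. Ring order: A and B are carried as intact benzene rings; ring C is closed in step 12; deprotection ends the route.

Assumption: the SMILES is read as (2S) at C2 and (S) at the side-chain stereocentre; (+)-sparteine and (bromomethyl)boronic acid pinacol ester are bought.

**Route**

Step 1
Reactants: 1 resorcinol (benzene-1,3-diol)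
Product: 2 1,3-bis(methoxymethoxy)benzene
Conditions: NaH, MOMCl, DMF, 0 °C → rt
Reagents that add atoms: chloromethyl methyl ether, COCCl
Why: Double Williamson O-alkylation of the bis-phenoxide; MOM is used because it later directs ortho-lithiation.

Step 2
Reactants: 2 1,3-bis(methoxymethoxy)benzene
Product: 4 3,5-bis(methoxymethoxy)phenol, via aryl pinacol boronate 3 (not isolated)
Conditions: B2pin2, [Ir(OMe)(cod)]2 (1.5 mol%), dtbpy (3 mol%), THF, 80 °C; then aq. NaOH, 30% H2O2, 0 °C → rt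
Reagents that add atoms: hydrogen peroxide, OO
Why: Sterically controlled Ir-catalysed C–H borylation takes the only C–H without an ortho substituent (C5), and alkaline peroxide oxidation of the aryl boronate gives the phenol in the same pot.

Step 3
Reactants: 4 3,5-bis(methoxymethoxy)phenol
Product: 5 tert-butyl[3,5-bis(methoxymethoxy)phenoxy]dimethylsilane
Conditions: TBSCl, imidazole, DMF, rt
Reagents that add atoms: tert-butyldimethylsilyl chloride, CC(C)(C)[Si](C)(C)Cl
Why: Silylation of the phenol gives a non-directing, bulky ether, so the next lithiation goes only between the two OMOM groups.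

Step 4
Reactants: 5 tert-butyl[3,5-bis(methoxymethoxy)phenoxy]dimethylsilane
Product: 8 2-{[4-(tert-butyldimethylsilyloxy)-2,6-bis(methoxymethoxy)phenyl]methyl}-4,4,5,5-tetramethyl-1,3,2-dioxaborolane, via aryllithium 6 (not isolated), via bromomethyl borate complex 7 (not isolated)
Conditions: n-BuLi, TMEDA, THF, −20 → 0 °C; BrCH2Bpin, −78 °C → rt
Reagents that add atoms: 2-(bromomethyl)-4,4,5,5-tetramethyl-1,3,2-dioxaborolane, BrCB1OC(C)(C)C(C)(C)O1
Why: Directed ortho-lithiation between the two OMOM groups, addition of the aryllithium to boron, then a Matteson-type 1,2-shift of the aryl group from boron to carbon with loss of bromide.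

Step 5
Reactants: 9 4-methylpent-3-en-1-ol
Product: 10 4-methylpent-3-en-1-yl 2,4,6-tri(propan-2-yl)benzoate
Conditions: 2,4,6-triisopropylbenzoyl chloride, Et3N, DMAP (cat.), CH2Cl2, reflux
Reagents that add atoms: 2,4,6-triisopropylbenzoyl chloride, CC(C)c1cc(C(C)C)c(C(Cl)=O)c(C(C)C)c1
Why: Esterification gives the hindered benzoate that allows sparteine-mediated α-lithiation and later serves as the leaving group.

Step 6
Reactants: 10 4-methylpent-3-en-1-yl 2,4,6-tri(propan-2-yl)benzoate; 8 benzylboronic ester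
Product: 13 2-[(2S)-1-{4-(tert-butyldimethylsilyloxy)-2,6-bis(methoxymethoxy)phenyl}-5-methylhex-4-en-2-yl]-4,4,5,5-tetramethyl-1,3,2-dioxaborolane, via lithiated benzoate 11 (not isolated), via benzyl borate complex 12 (not isolated)
Conditions: 10, s-BuLi, (+)-sparteine, Et2O, −78 °C, 5 h; then 8, −78 °C, 1 h; then reflux, 12 h
Reagents that add atoms: none
Why: Lithiation–borylation (Hoppe–Aggarwal): (+)-sparteine-controlled deprotonation gives the (R)-lithio ester, which binds boron with retention, and the benzyl group then migrates from boron to carbon anti to the benzoate (stereospecific 1,2-metallate shift with inversion), which sets the (S) side-chain centre.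

Step 7
Reactants: 13 (S)-secondary boronic ester; 14 2-bromopropene
Product: 19 3,5-bis(methoxymethoxy)-4-[(2S)-5-methyl-2-(prop-1-en-2-yl)hex-4-en-1-yl]phenol, via isopropenyllithium 15 (not isolated), via alkenyl borate complex 16 (not isolated), via iodo boronic ester 17 (not isolated), via silyl ether 18 (not isolated)
Conditions: 14, t-BuLi (2 equiv), Et2O/THF, −78 °C; then 13, −78 °C; I2 (1.2 equiv), MeOH/THF, −78 °C; NaOMe, MeOH, −78 → 0 °C; aq. Na2S2O3; then rt → 40 °C, 3 h
Reagents that add atoms: none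
Why: Zweifel olefination: iodonium formation on the alkenyl borate triggers a 1,2-shift of the secondary alkyl group from boron to carbon with retention, methoxide-induced anti-elimination of boron and iodide gives the isopropenyl group, and the same methoxide then cleaves the aryl TBS ether.

Step 8
Reactants: 19 3,5-bis(methoxymethoxy)-4-[(2S)-5-methyl-2-(prop-1-en-2-yl)hex-4-en-1-yl]phenol
Product: 21 1-{6-hydroxy-2,4-bis(methoxymethoxy)-3-[(2S)-5-methyl-2-(prop-1-en-2-yl)hex-4-en-1-yl]phenyl}ethan-1-one, via dilithio phenoxide 20 (not isolated)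
Conditions: n-BuLi (1.05 equiv), THF, −78 °C; s-BuLi (1.3 equiv), TMEDA, −78 → −20 °C; MeC(O)N(OMe)Me, −78 → 0 °C; aq. NH4Cl
Reagents that add atoms: N-methoxy-N-methylacetamide, CC(=O)N(C)OC
Why: Phenoxide- and MOM-directed ortho-lithiation at one of the two equivalent positions between OLi and OMOM, then Weinreb ketone synthesis; the side-chain centre is not touched.

Step 9
Reactants: 4 3,5-bis(methoxymethoxy)phenol
Product: 22 1,3,5-tris(methoxymethoxy)benzene
Conditions: NaH, MOMCl, DMF, 0 °C → rt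
Reagents that add atoms: chloromethyl methyl ether, COCCl
Why: Williamson O-alkylation of the phenoxide gives the symmetric tris-MOM ether for ring B.

Step 10
Reactants: 22 1,3,5-tris(methoxymethoxy)benzene
Product: 24 2,4,6-tris(methoxymethoxy)benzaldehyde, via aryllithium 23 (not isolated)
Conditions: n-BuLi, TMEDA, THF, 0 °C; DMF, −78 °C → rt; aq. NH4Cl
Reagents that add atoms: N,N-dimethylformamide, CN(C)C=O
Why: Directed ortho-lithiation (all three ring positions are equivalent) and formylation with DMF.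

Step 11
Reactants: 21 ring-A acetophenone; 24 2,4,6-tris(methoxymethoxy)benzaldehyde
Product: 25 (2E)-1-{6-hydroxy-2,4-bis(methoxymethoxy)-3-[(2S)-5-methyl-2-(prop-1-en-2-yl)hex-4-en-1-yl]phenyl}-3-[2,4,6-tris(methoxymethoxy)phenyl]prop-2-en-1-one
Conditions: KOH, EtOH/H2O, rt, 72 h; AcOH to pH 6 at 0 °C
Reagents that add atoms: none
Why: Claisen–Schmidt aldol condensation gives the E enone, and the chalcone stays open as its phenoxide in strong base.

Step 12
Reactants: 25 2'-hydroxychalcone
Product: 26 (2S)-5,7-bis(methoxymethoxy)-6-[(2S)-5-methyl-2-(prop-1-en-2-yl)hex-4-en-1-yl]-2-[2,4,6-tris(methoxymethoxy)phenyl]-2,3-dihydro-4H-chromen-4-one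
Conditions: 9-amino(9-deoxy)epi-quinidine 3,5-bis(trifluoromethyl)phenyl squaramide (10 mol%), toluene, 0 °C, 48 h
Reagents that add atoms: none
Why: Proposed new method: catalytic enantioselective 6-endo oxa-Michael ring closure of a non-activated 2'-hydroxychalcone that carries a 2,6-di-O-substituted β-aryl group, which has no precedent; the quinuclidine nitrogen deprotonates the ortho-acyl phenol (pKa about 8) to a tight ion pair while the squaramide N–H pair binds the enone carbonyl, which the 6'-OMOM group twists out of the ring plane so that closure is strongly downhill, and the bound phenoxide adds to one enantioface of Cβ to set C2 as S (sense assigned by analogy, the quinine-derived pseudo-enantiomer addresses the other face), while the tertiary amine is too weak to enolise C3 of the product so retro-Michael racemisation stays slow at 0 °C; closest known reaction type: cinchona thiourea/squaramide-catalysed oxa-Michael cyclisation of doubly activated alkylidene β-keto esters to flavanones.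

Step 13
Reactants: 26 penta-MOM flavanone
Product: 28 (2S)-5,7-dihydroxy-6-[(2S)-5-methyl-2-(prop-1-en-2-yl)hex-4-en-1-yl]-2-(2,4,6-trihydroxyphenyl)-2,3-dihydro-4H-chromen-4-one, via pentakis(trimethylsilyl) ether 27 (not isolated)
Conditions: TMSOTf, 2,2'-bipyridyl, MeCN, 0 °C → rt; then H2O
Reagents that add atoms: none
Why: Non-protic MOM-ether cleavage (aryl MOM ethers are converted into aryl TMS ethers that hydrolyse on aqueous work-up) avoids strong Brønsted acid or base, so the two alkenes and the labile C2 centre are kept.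

**Compound list**
1 | resorcinol (benzene-1,3-diol) | Oc1cccc(O)c1 | starting material
2 | 1,3-bis(methoxymethoxy)benzene | COCOc1cccc(OCOC)c1 | intermediate
3 | 2-[3,5-bis(methoxymethoxy)phenyl]-4,4,5,5-tetramethyl-1,3,2-dioxaborolane | COCOc1cc(OCOC)cc(c1)B1OC(C)(C)C(C)(C)O1 | intermediate
4 | 3,5-bis(methoxymethoxy)phenol | COCOc1cc(O)cc(OCOC)c1 | intermediate
5 | tert-butyl[3,5-bis(methoxymethoxy)phenoxy]dimethylsilane | COCOc1cc(OCOC)cc(O[Si](C)(C)C(C)(C)C)c1 | intermediate
6 | [4-(tert-butyldimethylsilyloxy)-2,6-bis(methoxymethoxy)phenyl]lithium | [Li]c1c(OCOC)cc(O[Si](C)(C)C(C)(C)C)cc1OCOC | intermediate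
7 | lithium (bromomethyl)[4-(tert-butyldimethylsilyloxy)-2,6-bis(methoxymethoxy)phenyl](pinacolato)borate | [Li+].BrC[B-]1(OC(C)(C)C(C)(C)O1)c1c(OCOC)cc(O[Si](C)(C)C(C)(C)C)cc1OCOC | intermediate
8 | 2-{[4-(tert-butyldimethylsilyloxy)-2,6-bis(methoxymethoxy)phenyl]methyl}-4,4,5,5-tetramethyl-1,3,2-dioxaborolane | COCOc1cc(O[Si](C)(C)C(C)(C)C)cc(OCOC)c1CB1OC(C)(C)C(C)(C)O1 | intermediate
9 | 4-methylpent-3-en-1-ol | CC(C)=CCCO | starting material
10 | 4-methylpent-3-en-1-yl 2,4,6-tri(propan-2-yl)benzoate | CC(C)=CCCOC(=O)c1c(C(C)C)cc(C(C)C)cc1C(C)C | intermediate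
11 | (1R)-1-lithio-4-methylpent-3-en-1-yl 2,4,6-tri(propan-2-yl)benzoate (as its (+)-sparteine complex) | [Li][C@H](CC=C(C)C)OC(=O)c1c(C(C)C)cc(C(C)C)cc1C(C)C | intermediate
12 | lithium (arylmethyl)[(1R)-4-methyl-1-(2,4,6-triisopropylbenzoyloxy)pent-3-en-1-yl](pinacolato)borate, aryl = 4-(tert-butyldimethylsilyloxy)-2,6-bis(methoxymethoxy)phenyl | [Li+].CC1(C)O[B-](Cc2c(OCOC)cc(O[Si](C)(C)C(C)(C)C)cc2OCOC)(OC1(C)C)[C@H](CC=C(C)C)OC(=O)c1c(C(C)C)cc(C(C)C)cc1C(C)C | intermediate
13 | 2-[(2S)-1-{4-(tert-butyldimethylsilyloxy)-2,6-bis(methoxymethoxy)phenyl}-5-methylhex-4-en-2-yl]-4,4,5,5-tetramethyl-1,3,2-dioxaborolane | CC1(C)OB(OC1(C)C)[C@@H](CC=C(C)C)Cc1c(OCOC)cc(O[Si](C)(C)C(C)(C)C)cc1OCOC | intermediate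
14 | 2-bromopropene | CC(Br)=C | starting material
15 | prop-1-en-2-yllithium | [Li]C(C)=C | intermediate
16 | lithium (prop-1-en-2-yl)[(2S)-1-aryl-5-methylhex-4-en-2-yl](pinacolato)borate, aryl as in 13 | [Li+].C=C(C)[B-]1(OC(C)(C)C(C)(C)O1)[C@@H](CC=C(C)C)Cc1c(OCOC)cc(O[Si](C)(C)C(C)(C)C)cc1OCOC | intermediate
17 | tertiary β-iodo boronic ester after the 1,2-shift (both epimers at the boron-bearing carbon; side-chain centre as in 13) | ICC(C)(B1OC(C)(C)C(C)(C)O1)[C@@H](CC=C(C)C)Cc1c(OCOC)cc(O[Si](C)(C)C(C)(C)C)cc1OCOC | intermediate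
18 | tert-butyl{3,5-bis(methoxymethoxy)-4-[(2S)-5-methyl-2-(prop-1-en-2-yl)hex-4-en-1-yl]phenoxy}dimethylsilane | C=C(C)[C@@H](CC=C(C)C)Cc1c(OCOC)cc(O[Si](C)(C)C(C)(C)C)cc1OCOC | intermediate
19 | 3,5-bis(methoxymethoxy)-4-[(2S)-5-methyl-2-(prop-1-en-2-yl)hex-4-en-1-yl]phenol | C=C(C)[C@@H](CC=C(C)C)Cc1c(OCOC)cc(O)cc1OCOC | intermediate
20 | O,2-dilithio derivative of 19 (lithium 2-lithio-3,5-bis(methoxymethoxy)-4-[(2S)-side chain]phenoxide) | C=C(C)[C@@H](CC=C(C)C)Cc1c(OCOC)cc(O[Li])c([Li])c1OCOC | intermediate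
21 | 1-{6-hydroxy-2,4-bis(methoxymethoxy)-3-[(2S)-5-methyl-2-(prop-1-en-2-yl)hex-4-en-1-yl]phenyl}ethan-1-one | C=C(C)[C@@H](CC=C(C)C)Cc1c(OCOC)cc(O)c(C(C)=O)c1OCOC | intermediate
22 | 1,3,5-tris(methoxymethoxy)benzene | COCOc1cc(OCOC)cc(OCOC)c1 | intermediate
23 | [2,4,6-tris(methoxymethoxy)phenyl]lithium | [Li]c1c(OCOC)cc(OCOC)cc1OCOC | intermediate
24 | 2,4,6-tris(methoxymethoxy)benzaldehyde | COCOc1cc(OCOC)c(C=O)c(OCOC)c1 | intermediate
25 | (2E)-1-{6-hydroxy-2,4-bis(methoxymethoxy)-3-[(2S)-5-methyl-2-(prop-1-en-2-yl)hex-4-en-1-yl]phenyl}-3-[2,4,6-tris(methoxymethoxy)phenyl]prop-2-en-1-one | C=C(C)[C@@H](CC=C(C)C)Cc1c(OCOC)cc(O)c(C(=O)/C=C/c2c(OCOC)cc(OCOC)cc2OCOC)c1OCOC | intermediate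
26 | (2S)-5,7-bis(methoxymethoxy)-6-[(2S)-5-methyl-2-(prop-1-en-2-yl)hex-4-en-1-yl]-2-[2,4,6-tris(methoxymethoxy)phenyl]-2,3-dihydro-4H-chromen-4-one | C=C(C)[C@@H](CC=C(C)C)Cc1c(OCOC)cc2c(c1OCOC)C(=O)C[C@@H](c1c(OCOC)cc(OCOC)cc1OCOC)O2 | intermediate
27 | (2S)-6-[(2S)-5-methyl-2-(prop-1-en-2-yl)hex-4-en-1-yl]-5,7-bis(trimethylsilyloxy)-2-[2,4,6-tris(trimethylsilyloxy)phenyl]-2,3-dihydro-4H-chromen-4-one | C=C(C)[C@@H](CC=C(C)C)Cc1c(O[Si](C)(C)C)cc2c(c1O[Si](C)(C)C)C(=O)C[C@@H](c1c(O[Si](C)(C)C)cc(O[Si](C)(C)C)cc1O[Si](C)(C)C)O2 | intermediate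
28 | (2S)-5,7-dihydroxy-6-[(2S)-5-methyl-2-(prop-1-en-2-yl)hex-4-en-1-yl]-2-(2,4,6-trihydroxyphenyl)-2,3-dihydro-4H-chromen-4-one | C=C(C)[C@@H](CC=C(C)C)Cc1c(O)cc2c(c1O)C(=O)C[C@@H](c1c(O)cc(O)cc1O)O2 | target

**Step count and risk**
Total steps: 13. Longest linear sequence: 10 steps (1, 2, 3, 4, 6, 7, 8, 11, 12, 13).

Three steps most likely to fail:

Step 12 (the proposed new step). The electron-rich, doubly ortho-substituted β-aryl group may make closure slow, and the ee or the sense of induction may differ from the prediction. The fallback uses known chemistry and sets out from 25. Sodium acetate in refluxing ethanol closes the ring without stereocontrol to 26 and its C2 epimer, (2R)-5,7-bis(methoxymethoxy)-6-[(2S)-5-methyl-2-(prop-1-en-2-yl)hex-4-en-1-yl]-2-[2,4,6-tris(methoxymethoxy)phenyl]-2,3-dihydro-4H-chromen-4-one F3. The two are diastereomers and are separated by preparative HPLC. F3 is reopened to 25 with KOH in ethanol and recycled; only the O1 oxygen is free at this stage, so no regioisomer can form. The fallback comes back to the route at 26.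

Step 8. Ring lithiation of the lithium phenoxide may be incomplete, or the Weinreb amide may react at oxygen. The fallback sets out from 19. Magnesium-mediated ortho-formylation (MgCl2, Et3N, paraformaldehyde, MeCN, reflux) gives 6-hydroxy-2,4-bis(methoxymethoxy)-3-[(2S)-5-methyl-2-(prop-1-en-2-yl)hex-4-en-1-yl]benzaldehyde F1. Addition of MeMgBr in THF at 0 °C gives 1-{6-hydroxy-2,4-bis(methoxymethoxy)-3-[(2S)-5-methyl-2-(prop-1-en-2-yl)hex-4-en-1-yl]phenyl}ethan-1-ol F2 as a mixture of carbinol epimers. Oxidation of the benzylic alcohol with MnO2 in CH2Cl2 (or Dess–Martin periodinane) returns to the route at 21.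

Step 13. The very electron-rich B ring makes the C2–O1 bond easy to ionise under Lewis acid, which would epimerise C2; cleavage of five MOM groups may also be incomplete. Once the phenols are free, any ring opening would also give the 8-substituted isomer, so base must be avoided. The fallback sets out from 26 and gives up the stereoretentive deprotection: a fast thiol-assisted cleavage (ZnBr2, n-PrSH, CH2Cl2, 0 °C, 10 min) is accepted with partial C2 scrambling. The epimer (2R)-5,7-dihydroxy-6-[(2S)-5-methyl-2-(prop-1-en-2-yl)hex-4-en-1-yl]-2-(2,4,6-trihydroxyphenyl)-2,3-dihydro-4H-chromen-4-one F4 is a diastereomer of the target and is removed by preparative HPLC; it is not recycled, for the reason given above. The fallback comes back to the route at 28.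

**Further compounds**
F1 | step 8 | 6-hydroxy-2,4-bis(methoxymethoxy)-3-[(2S)-5-methyl-2-(prop-1-en-2-yl)hex-4-en-1-yl]benzaldehyde | C=C(C)[C@@H](CC=C(C)C)Cc1c(OCOC)cc(O)c(C=O)c1OCOC
F2 | step 8 | 1-{6-hydroxy-2,4-bis(methoxymethoxy)-3-[(2S)-5-methyl-2-(prop-1-en-2-yl)hex-4-en-1-yl]phenyl}ethan-1-ol | C=C(C)[C@@H](CC=C(C)C)Cc1c(OCOC)cc(O)c(C(C)O)c1OCOC
F3 | step 12 | (2R)-5,7-bis(methoxymethoxy)-6-[(2S)-5-methyl-2-(prop-1-en-2-yl)hex-4-en-1-yl]-2-[2,4,6-tris(methoxymethoxy)phenyl]-2,3-dihydro-4H-chromen-4-one | C=C(C)[C@@H](CC=C(C)C)Cc1c(OCOC)cc2c(c1OCOC)C(=O)C[C@H](c1c(OCOC)cc(OCOC)cc1OCOC)O2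
F4 | step 13 | (2R)-5,7-dihydroxy-6-[(2S)-5-methyl-2-(prop-1-en-2-yl)hex-4-en-1-yl]-2-(2,4,6-trihydroxyphenyl)-2,3-dihydro-4H-chromen-4-one | C=C(C)[C@@H](CC=C(C)C)Cc1c(O)cc2c(c1O)C(=O)C[C@H](c1c(O)cc(O)cc1O)O2
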